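**Retrosynthetic overview**
- The target is the (S)-carvotanacetone skeleton carrying four C–O bonds. The six-membered ring and the isopropyl stereocentre come intact from (S)-(+)-carvone, so no ring is formed and no C–C bond is made.
- C6–OAc ⇒ α′-acetoxylation of the enone (last step).
- C7–O tiglate ⇒ direct allylic C–H acyloxylation of the enone methyl group with tiglic acid (new catalytic step).
- C4–O tiglate (cis to isopropyl) ⇒ Mitsunobu inversion of the trans γ-hydroxy enone, which comes from singlet-oxygen 1,4-oxygenation of the dienyl acetate of carvotanacetone.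
- Carvotanacetone ⇒ (S)-(+)-carvone by selective hydrogenation.

Assumption: locants C1–C7 follow cyclohex-2-en-1-one numbering (C1 carbonyl, C7 the exocyclic carbon on C2); read this way the target is (4S,5S,6R) with two (E)-2-methylbut-2-enoate (tiglate) esters.

**Route**

Step 1
Reactants: 1 (S)-(+)-carvone, (5S)-2-methyl-5-(prop-1-en-2-yl)cyclohex-2-en-1-one
Product: 2 (S)-carvotanacetone, (5S)-2-methyl-5-(propan-2-yl)cyclohex-2-en-1-one
Conditions: H2 (1 atm), RhCl(PPh3)3 (2 mol %), benzene, rt
Reagents that add atoms: none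
Why: Chemoselective homogeneous hydrogenation, in which RhCl(PPh3)3 reduces the unhindered 1,1-disubstituted isopropenyl olefin much faster than the trisubstituted enone olefin and leaves the C5 stereocentre from the chiral pool untouched.

Step 2
Reactants: 2 (S)-carvotanacetone
Product: 3 (5S)-2-methyl-5-(propan-2-yl)cyclohexa-1,3-dien-1-yl acetate
Conditions: isopropenyl acetate (solvent), TsOH·H2O (5 mol %), reflux, slow distillation
Reagents that add atoms: isopropenyl acetate, CC(=C)OC(C)=O
Why: Acid-catalysed enol acetylation under equilibrating conditions gives the thermodynamic through-conjugated dienyl acetate by loss of a C4 proton, while C5 stays sp3 and keeps its configuration.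

Step 3
Reactants: 3 (5S)-2-methyl-5-(propan-2-yl)cyclohexa-1,3-dien-1-yl acetate
Product: 5 (4S,5S)-4-hydroxy-2-methyl-5-(propan-2-yl)cyclohex-2-en-1-one, via acetoxy endoperoxide 4 (not isolated)
Conditions: O2, tetraphenylporphyrin (0.5 mol %), white LEDs, CH2Cl2, −40 °C; then Zn dust, AcOH, 0 °C
Reagents that add atoms: dioxygen, O=O
Why: Singlet-oxygen [4+2] cycloaddition to the cisoid diene puts oxygen on C1 and C4 only and is expected to enter mainly anti to the C5 isopropyl group, which sets C4 as S (OH trans to isopropyl; the minor C4 epimer is removed by chromatography), and O–O reduction gives a hemiketal acetate that collapses to the enone.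

Step 4
Reactants: 5 (4S,5S)-4-hydroxy-2-methyl-5-(propan-2-yl)cyclohex-2-en-1-one; 6 tiglic acid, (2E)-2-methylbut-2-enoic acid (1.5 equiv)
Product: 7 (1R,6S)-3-methyl-4-oxo-6-(propan-2-yl)cyclohex-2-en-1-yl (2E)-2-methylbut-2-enoate
Conditions: PPh3, DIAD, THF, 0 °C to rt
Reagents that add atoms: none
Why: Mitsunobu esterification, in which tiglate displaces the oxyphosphonium of the allylic alcohol by SN2 with inversion, so the trans alcohol becomes the cis C4–O stereocentre of the target and the first tiglate is installed in the same C–O bond-forming event.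

Step 5
Reactants: 7 (1R,6S)-3-methyl-4-oxo-6-(propan-2-yl)cyclohex-2-en-1-yl (2E)-2-methylbut-2-enoate; 6 tiglic acid (3 equiv)
Product: 8 [(3R,4S)-3-{[(2E)-2-methylbut-2-enoyl]oxy}-6-oxo-4-(propan-2-yl)cyclohex-1-en-1-yl]methyl (2E)-2-methylbut-2-enoate
Conditions: [Cp*RhCl2]2 (2.5 mol %), AgSbF6 (10 mol %), Ag2O (1.1 equiv), 4 Å sieves, 1,2-dichloroethane, 60 °C
Reagents that add atoms: none
Why: Proposed new method: a cationic Cp*Rh tiglate (trivalent rhodium) bound to the enone cleaves a C7–H bond by carboxylate-assisted metalation–deprotonation (the methyl group is the only primary, unhindered allylic C–H next to the ketone, since C4–H is tertiary and flanked by ester and isopropyl) to give a 2-acyl η3-allyl rhodium species, oxidation by silver tiglate formed in situ to tetravalent rhodium then triggers C–O reductive elimination at the CH2 terminus, the only position that restores enone conjugation, and the closest known reaction type is Cp*Rh/Cp*Ir-catalysed allylic C–H amination, etherification and acetoxylation of unactivated di- and trisubstituted olefins through oxidatively induced reductive elimination, not yet shown for the α-methyl group of an enone or with a carboxylate other than acetate retained in the product.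

Step 6
Reactants: 8 [(3R,4S)-3-{[(2E)-2-methylbut-2-enoyl]oxy}-6-oxo-4-(propan-2-yl)cyclohex-1-en-1-yl]methyl (2E)-2-methylbut-2-enoate
Product: 9 [(3S,4S,5R)-5-(acetyloxy)-3-{[(2E)-2-methylbut-2-enoyl]oxy}-6-oxo-4-(propan-2-yl)cyclohex-1-en-1-yl]methyl (2E)-2-methylbut-2-enoate (CNP0218511.1)
Conditions: Mn(OAc)3·2H2O (4 equiv), benzene–AcOH (10:1), reflux (Dean–Stark)
Reagents that add atoms: manganese triacetate, CC(=O)[O-].CC(=O)[O-].CC(=O)[O-].[Mn+3]
Why: α′-Acetoxylation of an enone with Mn(OAc)3 (trivalent manganese enolate, then acetate transfer to C6), where acetate arrives anti to the adjacent isopropyl group and the epimerisable product is the thermodynamically preferred equatorial acetate, so C6 is set R (OAc trans to isopropyl).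

**Compound list**
1 | (S)-(+)-carvone, (5S)-2-methyl-5-(prop-1-en-2-yl)cyclohex-2-en-1-one | CC1=CC[C@@H](CC1=O)C(C)=C | starting material
2 | (S)-carvotanacetone, (5S)-2-methyl-5-(propan-2-yl)cyclohex-2-en-1-one | CC1=CC[C@@H](CC1=O)C(C)C | intermediate
3 | (5S)-2-methyl-5-(propan-2-yl)cyclohexa-1,3-dien-1-yl acetate | CC1=C(OC(C)=O)C[C@@H](C(C)C)C=C1 | intermediate
4 | (1R,4S,8S)-6-methyl-8-(propan-2-yl)-2,3-dioxabicyclo[2.2.2]oct-5-en-1-yl acetate (peroxide bridge anti to isopropyl; not isolated) | CC1=C[C@H]2OO[C@]1(OC(C)=O)C[C@H]2C(C)C | intermediate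
5 | (4S,5S)-4-hydroxy-2-methyl-5-(propan-2-yl)cyclohex-2-en-1-one (OH trans to isopropyl) | CC1=C[C@@H](O)[C@H](C(C)C)CC1=O | intermediate
6 | tiglic acid, (2E)-2-methylbut-2-enoic acid | C/C=C(\C)C(=O)O | starting material
7 | (1R,6S)-3-methyl-4-oxo-6-(propan-2-yl)cyclohex-2-en-1-yl (2E)-2-methylbut-2-enoate (ester cis to isopropyl) | CC1=C[C@H](OC(=O)/C(C)=C/C)[C@H](C(C)C)CC1=O | intermediate
8 | [(3R,4S)-3-{[(2E)-2-methylbut-2-enoyl]oxy}-6-oxo-4-(propan-2-yl)cyclohex-1-en-1-yl]methyl (2E)-2-methylbut-2-enoate | C/C=C(\C)C(=O)OCC1=C[C@H](OC(=O)/C(C)=C/C)[C@H](C(C)C)CC1=O | intermediate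
9 | [(3S,4S,5R)-5-(acetyloxy)-3-{[(2E)-2-methylbut-2-enoyl]oxy}-6-oxo-4-(propan-2-yl)cyclohex-1-en-1-yl]methyl (2E)-2-methylbut-2-enoate | C/C=C(\C)C(=O)OCC1=C[C@H](OC(=O)/C(C)=C/C)[C@H](C(C)C)[C@@H](OC(C)=O)C1=O | target

**Totals**
Total steps: 6. Longest linear sequence: 6 steps, from (S)-(+)-carvone.

**Three steps most likely to fail**

Step 5 (the new C–H tigloyloxylation). The electron-poor enone may not turn over, a tiglate methyl group may be activated instead, or α′-enolisation may lead to loss of tiglic acid and aromatisation. The fallback uses known chemistry, sets out from 7 and comes back at 8. Luche reduction of 7 (NaBH4, CeCl3·7H2O, MeOH, −78 °C) gives the allylic alcohol (1R,4S,6S)-4-hydroxy-3-methyl-6-(propan-2-yl)cyclohex-2-en-1-yl (2E)-2-methylbut-2-enoate F1; the carbinol configuration does not matter. With the ketone gone the ring alkene is an ordinary trisubstituted olefin, so catalytic SeO2 with t-BuOOH (CH2Cl2, rt) hydroxylates the methyl group on its more substituted carbon by the usual ene/[2,3] sequence and gives the diol (1R,4S,6S)-4-hydroxy-3-(hydroxymethyl)-6-(propan-2-yl)cyclohex-2-en-1-yl (2E)-2-methylbut-2-enoate F2. Tigloyl chloride with 2,4,6-collidine at −78 °C acylates the primary allylic alcohol selectively to [(3R,4S,6S)-6-hydroxy-3-{[(2E)-2-methylbut-2-enoyl]oxy}-4-(propan-2-yl)cyclohex-1-en-1-yl]methyl (2E)-2-methylbut-2-enoate F3. Dess–Martin oxidation of the remaining secondary allylic alcohol then gives 8.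

Step 4 (Mitsunobu with tiglic acid). The carbinol sits next to the isopropyl-bearing carbon, tiglic acid is a weak pronucleophile, and elimination would lead to the dienone and on to carvacrol. The fallback separates inversion from acylation, sets out from 5 and comes back at 7. Mitsunobu reaction with the much more acidic 4-nitrobenzoic acid (PPh3, DIAD, toluene, 0 °C) gives the inverted ester (1R,6S)-3-methyl-4-oxo-6-(propan-2-yl)cyclohex-2-en-1-yl 4-nitrobenzoate F4. Methanolysis (K2CO3, MeOH, 0 °C) frees the cis alcohol (4R,5S)-4-hydroxy-2-methyl-5-(propan-2-yl)cyclohex-2-en-1-one F5, which is acylated with retention by tigloyl chloride, pyridine and DMAP to give 7. F5 is also the minor epimer from step 3, so this acylation lets both epimers converge on 7.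

Step 6 (Mn(OAc)3 α′-acetoxylation). Diastereoselectivity may be modest and the hindered C6 position may react slowly on a late intermediate carrying three esters. The fallback is an enolate-based Rubottom sequence that sets out from 8 and comes back at 9. Kinetic enolisation at C6 with in-situ silylation (LiHMDS, Et3SiCl, THF, −78 °C) gives the cross-conjugated silyl dienol ether [(3R,4R)-3-{[(2E)-2-methylbut-2-enoyl]oxy}-4-(propan-2-yl)-6-[(triethylsilyl)oxy]cyclohexa-1,5-dien-1-yl]methyl (2E)-2-methylbut-2-enoate F6. Oxidation with dimethyldioxirane (acetone/CH2Cl2, −78 °C) on the face anti to isopropyl, followed by citric acid in MeOH, gives the α′-hydroxy ketone [(3S,4R,5R)-5-hydroxy-3-{[(2E)-2-methylbut-2-enoyl]oxy}-6-oxo-4-(propan-2-yl)cyclohex-1-en-1-yl]methyl (2E)-2-methylbut-2-enoate F7. Acetylation (Ac2O, pyridine, DMAP) gives 9.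

**Further compounds**
F1 | step 5 | (1R,4S,6S)-4-hydroxy-3-methyl-6-(propan-2-yl)cyclohex-2-en-1-yl (2E)-2-methylbut-2-enoate | CC1=C[C@H](OC(=O)/C(C)=C/C)[C@H](C(C)C)C[C@@H]1O
F2 | step 5 | (1R,4S,6S)-4-hydroxy-3-(hydroxymethyl)-6-(propan-2-yl)cyclohex-2-en-1-yl (2E)-2-methylbut-2-enoate | OCC1=C[C@H](OC(=O)/C(C)=C/C)[C@H](C(C)C)C[C@@H]1O
F3 | step 5 | [(3R,4S,6S)-6-hydroxy-3-{[(2E)-2-methylbut-2-enoyl]oxy}-4-(propan-2-yl)cyclohex-1-en-1-yl]methyl (2E)-2-methylbut-2-enoate | C/C=C(\C)C(=O)OCC1=C[C@H](OC(=O)/C(C)=C/C)[C@H](C(C)C)C[C@@H]1O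
F4 | step 4 | (1R,6S)-3-methyl-4-oxo-6-(propan-2-yl)cyclohex-2-en-1-yl 4-nitrobenzoate | CC1=C[C@H](OC(=O)c2ccc(cc2)[N+](=O)[O-])[C@H](C(C)C)CC1=O
F5 | step 4 | (4R,5S)-4-hydroxy-2-methyl-5-(propan-2-yl)cyclohex-2-en-1-one | CC1=C[C@H](O)[C@H](C(C)C)CC1=O
F6 | step 6 | [(3R,4R)-3-{[(2E)-2-methylbut-2-enoyl]oxy}-4-(propan-2-yl)-6-[(triethylsilyl)oxy]cyclohexa-1,5-dien-1-yl]methyl (2E)-2-methylbut-2-enoate | C/C=C(\C)C(=O)OCC1=C[C@H](OC(=O)/C(C)=C/C)[C@H](C(C)C)C=C1O[Si](CC)(CC)CC
F7 | step 6 | [(3S,4R,5R)-5-hydroxy-3-{[(2E)-2-methylbut-2-enoyl]oxy}-6-oxo-4-(propan-2-yl)cyclohex-1-en-1-yl]methyl (2E)-2-methylbut-2-enoate | C/C=C(\C)C(=O)OCC1=C[C@H](OC(=O)/C(C)=C/C)[C@H](C(C)C)[C@@H](O)C1=O
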